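**Retrosynthetic overview**

- Ring A is numbered from the carboxyl carbon (C1). The strategy rests on its C3 benzylic carbon, which carries OMe and the isobutyl chain and lies ortho to the C2 methoxy and para to the C6 aryloxy oxygen, so an O-methyl oxocarbenium ion at this carbon is strongly stabilised.
- Key disconnection: the Cα–OMe and Cα–CH2 bonds are cut together, back to aldehyde 15, MeOSiMe3 (16) and methallylsilane (17). Their union under a chiral silylium imidodiphosphorimidate ion pair sets the (R) centre.
- The ring B formyl group travels as CH2OPiv and the ring B phenol as OPiv. After the key step, alkene hydrogenation, global saponification and MnO2 oxidation give the target.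
- The diaryl ether is cut at the ring A C6–O bond: SNAr of ring B phenol 11 on fluoride 5, activated by its para formyl group (the key-step aldehyde) and its ortho ester. The MOM groups are then exchanged for pivalates.
- No ring is formed. Ring A comes from 2-bromo-5-fluoroanisole (1) and ring B from 3-hydroxy-5-methylbenzoic acid (6), whose second phenolic oxygen is added by directed metalation, borylation and oxidation.

Key step: step 9

Assumption: which antipode of the catalyst leaves the Re face of ion 18 open cannot be derived with certainty; the (S,S) form is written, and the (R,R) form would be taken if a first trial showed the opposite sense.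

**Route**

Step 1
Reactants: 1 2-bromo-5-fluoroanisole
Product: 3 methyl 3-bromo-6-fluoro-2-methoxybenzoate, via aryllithium 2 (not isolated)
Conditions: LiN(iPr)2, THF, −78 °C; then cannulated into ClCO2Me (3 equiv), THF, −78 °C
Reagents that add atoms: methyl chloroformate, COC(=O)Cl
Why: Directed ortho-metalation: the proton between fluorine and methoxy is the most acidic on the ring, so the amide base should remove it at −78 °C without touching the bromide, and acylation of the aryllithium gives an ester whose two ortho substituents protect it from a second addition.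

Step 2
Reactants: 3 methyl 3-bromo-6-fluoro-2-methoxybenzoate
Product: 5 methyl 6-fluoro-3-formyl-2-methoxybenzoate, via arylmagnesium chloride 4 (not isolated)
Conditions: iPrMgCl·LiCl, THF, −15 °C; DMF, −15 → 0 °C; aq. NH4Cl
Reagents that add atoms: N,N-dimethylformamide, CN(C)C=O
Why: Bromine–magnesium exchange should be fast on this electron-poor bromide with an ortho methoxy group at a temperature where the di-ortho-substituted ester is not attacked, and DMF formylates the arylmagnesium (Bouveault formylation).

Step 3
Reactants: 6 3-hydroxy-5-methylbenzoic acid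
Product: 7 3-(hydroxymethyl)-5-methylphenol
Conditions: BH3·THF, THF, 0 °C → rt; MeOH quench
Reagents that add atoms: none
Why: Borane reduction of a carboxylic acid proceeds through the acyloxyborane and is selective for the acid, the phenol only consuming hydride as an aryloxyborane that is hydrolysed on work-up.

Step 4
Reactants: 7 3-(hydroxymethyl)-5-methylphenol
Product: 8 1-(methoxymethoxy)-3-[(methoxymethoxy)methyl]-5-methylbenzene
Conditions: NaH, MOMCl, THF/DMF, 0 °C → rt
Reagents that add atoms: chloromethyl methyl ether, COCCl
Why: Williamson-type alkylation of the phenoxide and the alkoxide gives two base-stable acetals that also serve as the directing groups for step 5.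

Step 5
Reactants: 8 1-(methoxymethoxy)-3-[(methoxymethoxy)methyl]-5-methylbenzene
Product: 11 2-(methoxymethoxy)-6-[(methoxymethoxy)methyl]-4-methylphenol, via aryllithium 9 (not isolated), via arylboronate 10 (not isolated)
Conditions: n-BuLi, Et2O, 0 °C; B(OMe)3, −78 °C → rt; H2O2, aq. NaOH, 0 °C
Reagents that add atoms: hydrogen peroxide, OO
Why: Directed ortho-metalation should take place at the one ring position where both the OMOM and the CH2OMOM oxygens can hold lithium, and borylation followed by oxidative 1,2-aryl shift (boronate oxidation) turns that C–Li bond into the phenol, which fixes the ring B pattern (OH para to methyl, flanked by OMOM and CH2OMOM).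

Step 6
Reactants: 11 2-(methoxymethoxy)-6-[(methoxymethoxy)methyl]-4-methylphenol; 5 methyl 6-fluoro-3-formyl-2-methoxybenzoate
Product: 12 methyl 3-formyl-2-methoxy-6-{2-(methoxymethoxy)-6-[(methoxymethoxy)methyl]-4-methylphenoxy}benzoate
Conditions: K2CO3, DMF, 60 °C
Reagents that add atoms: none
Why: Nucleophilic aromatic substitution by addition–elimination (SNAr): the fluoride of 5 is activated by the para formyl and ortho ester groups, and the electron-rich phenoxide carries only base-stable acetals, so the diaryl ether should form under mild carbonate conditions with the key-step aldehyde already in place.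

Step 7
Reactants: 12 methyl 3-formyl-2-methoxy-6-{2-(methoxymethoxy)-6-[(methoxymethoxy)methyl]-4-methylphenoxy}benzoate
Product: 13 methyl 3-formyl-6-[2-hydroxy-6-(hydroxymethyl)-4-methylphenoxy]-2-methoxybenzoate
Conditions: 3 M aq. HCl, THF, 50 °C
Reagents that add atoms: none
Why: Acid hydrolysis cleaves the aryl and the primary alkyl MOM acetals, while the aryl methyl ether, the hindered methyl ester, the aldehyde and the diaryl ether are stable, and the absence of base avoids Smiles migration of the activated ring A onto the freed hydroxyl groups.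

Step 8
Reactants: 13 methyl 3-formyl-6-[2-hydroxy-6-(hydroxymethyl)-4-methylphenoxy]-2-methoxybenzoate; 14 pivaloyl chloride
Product: 15 methyl 3-formyl-2-methoxy-6-{4-methyl-2-(pivaloyloxy)-6-[(pivaloyloxy)methyl]phenoxy}benzoate
Conditions: 14 (2.5 equiv), pyridine, DMAP (cat.), CH2Cl2, 0 °C → rt
Reagents that add atoms: pivaloyl chloride (second equivalent), CC(C)(C)C(=O)Cl
Why: DMAP-catalysed acylation with two equivalents of the acid chloride esterifies the phenol and the primary alcohol without touching the aldehyde, and gives non-ionisable groups that should tolerate the silylium catalyst of step 9, where acetals would ionise.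

Step 9
Reactants: 15 methyl 3-formyl-2-methoxy-6-{4-methyl-2-(pivaloyloxy)-6-[(pivaloyloxy)methyl]phenoxy}benzoate; 16 methoxytrimethylsilane; 17 methallyltrimethylsilane
Product: 19 methyl 2-methoxy-3-[(1R)-1-methoxy-3-methylbut-3-en-1-yl]-6-{4-methyl-2-(pivaloyloxy)-6-[(pivaloyloxy)methyl]phenoxy}benzoate, via oxocarbenium ion 18 (not isolated)
Conditions: (S,S)-IDPi acid HN[P(=NTf)(3,3'-Ar2-BINOLate)]2 with Ar = 3,5-(CF3)2C6H3 (5 mol%), 16 (3 equiv), 17 (2 equiv), toluene, −78 °C; Et3N quench at −78 °C
Reagents that add atoms: none
Why: Proposed new method: the acid is silylated in the flask by the allylsilane, the resulting silylium ion pair silylates the aldehyde oxygen, MeOSiMe3 adds, and loss of (Me3Si)2O gives the (E)-O-methyl oxocarbenium ion 18 held as a contact ion pair by the confined chiral anion; methallylsilane then attacks through an open transition state and the β-silyl cation hands Me3Si+ back to the anion, closing the cycle. The closest known reactions are the racemic Lewis-acid-catalysed three-component Hosomi–Sakurai etherifying allylation of aldehydes with alkoxysilanes and allylsilanes, and the imidodiphosphorimidate-catalysed enantioselective Hosomi–Sakurai allylation of aldehydes; their merger at an acyclic aryl oxocarbenium ion has not been shown. No ring is closed. The one new stereocentre is controlled by the counter-anion, which has to leave the Re face of the oxocarbenium carbon open so that C–C bond formation gives the (1R) ether. The step needs ether transfer to outrun direct allylation of the silylated aldehyde and needs the product not to ionise again: the C2 methoxy and C6 aryloxy donors of ring A make ion 18 form readily from the mixed silyl acetal, the excess of MeOSiMe3 keeps the aldehyde in the acetal manifold, and running and quenching at −78 °C should keep the product ether configurationally intact. The methyl ester and the two pivalates are weak, non-ionisable Lewis bases and should remain spectators.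

Step 10
Reactants: 19 methyl 2-methoxy-3-[(1R)-1-methoxy-3-methylbut-3-en-1-yl]-6-{4-methyl-2-(pivaloyloxy)-6-[(pivaloyloxy)methyl]phenoxy}benzoate
Product: 20 methyl 2-methoxy-3-[(1R)-1-methoxy-3-methylbutyl]-6-{4-methyl-2-(pivaloyloxy)-6-[(pivaloyloxy)methyl]phenoxy}benzoate
Conditions: H2 (3 bar), RhCl(PPh3)3 (5 mol%), benzene/EtOH 1:1, rt
Reagents that add atoms: none
Why: Homogeneous hydrogenation with RhCl(PPh3)3 reduces the 1,1-disubstituted alkene without hydrogenolysis of the benzylic C–O bond and without double-bond migration towards the stereocentre, both of which palladium on carbon could cause.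

Step 11
Reactants: 20 methyl 2-methoxy-3-[(1R)-1-methoxy-3-methylbutyl]-6-{4-methyl-2-(pivaloyloxy)-6-[(pivaloyloxy)methyl]phenoxy}benzoate
Product: 21 6-[2-hydroxy-6-(hydroxymethyl)-4-methylphenoxy]-2-methoxy-3-[(1R)-1-methoxy-3-methylbutyl]benzoic acid
Conditions: KOH (10 equiv), MeOH/H2O 4:1, 70 °C; then 1 M HCl to pH 4 at 0 °C
Reagents that add atoms: potassium hydroxide, [K+].[OH-]
Why: Saponification (acyl–oxygen ester hydrolysis) should cleave the aryl pivalate, the benzyl pivalate and, more slowly, the di-ortho-substituted methyl benzoate, while the benzylic methyl ether is inert to base and the cold, weakly acidic work-up avoids its ionisation.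

Step 12
Reactants: 21 6-[2-hydroxy-6-(hydroxymethyl)-4-methylphenoxy]-2-methoxy-3-[(1R)-1-methoxy-3-methylbutyl]benzoic acid
Product: 22 6-(2-formyl-6-hydroxy-4-methylphenoxy)-2-methoxy-3-[(1R)-1-methoxy-3-methylbutyl]benzoic acid
Conditions: activated MnO2 (excess), EtOAc, rt
Reagents that add atoms: none
Why: MnO2 oxidises benzylic alcohols selectively on its surface and stops at the aldehyde, a single phenol and a carboxylic acid should be tolerated, and the neutral conditions keep the acid-labile benzylic ether and its configuration.

**Compound list**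

1 | 2-bromo-5-fluoroanisole | COc1cc(F)ccc1Br | starting material
2 | (3-bromo-6-fluoro-2-methoxyphenyl)lithium | COc1c(Br)ccc(F)c1[Li] | intermediate
3 | methyl 3-bromo-6-fluoro-2-methoxybenzoate | COC(=O)c1c(F)ccc(Br)c1OC | intermediate
4 | [4-fluoro-2-methoxy-3-(methoxycarbonyl)phenyl]magnesium chloride | COC(=O)c1c(F)ccc([Mg]Cl)c1OC | intermediate
5 | methyl 6-fluoro-3-formyl-2-methoxybenzoate | COC(=O)c1c(F)ccc(C=O)c1OC | intermediate
6 | 3-hydroxy-5-methylbenzoic acid | Cc1cc(O)cc(C(=O)O)c1 | starting material
7 | 3-(hydroxymethyl)-5-methylphenol | Cc1cc(O)cc(CO)c1 | intermediate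
8 | 1-(methoxymethoxy)-3-[(methoxymethoxy)methyl]-5-methylbenzene | Cc1cc(OCOC)cc(COCOC)c1 | intermediate
9 | {2-(methoxymethoxy)-6-[(methoxymethoxy)methyl]-4-methylphenyl}lithium | Cc1cc(OCOC)c([Li])c(COCOC)c1 | intermediate
10 | dimethyl {2-(methoxymethoxy)-6-[(methoxymethoxy)methyl]-4-methylphenyl}boronate | Cc1cc(OCOC)c(B(OC)OC)c(COCOC)c1 | intermediate
11 | 2-(methoxymethoxy)-6-[(methoxymethoxy)methyl]-4-methylphenol | Cc1cc(OCOC)c(O)c(COCOC)c1 | intermediate
12 | methyl 3-formyl-2-methoxy-6-{2-(methoxymethoxy)-6-[(methoxymethoxy)methyl]-4-methylphenoxy}benzoate | COc1c(C=O)ccc(Oc2c(OCOC)cc(C)cc2COCOC)c1C(=O)OC | intermediate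
13 | methyl 3-formyl-6-[2-hydroxy-6-(hydroxymethyl)-4-methylphenoxy]-2-methoxybenzoate | COc1c(C=O)ccc(Oc2c(O)cc(C)cc2CO)c1C(=O)OC | intermediate
14 | pivaloyl chloride | CC(C)(C)C(=O)Cl | starting material
15 | methyl 3-formyl-2-methoxy-6-{4-methyl-2-(pivaloyloxy)-6-[(pivaloyloxy)methyl]phenoxy}benzoate | COc1c(C=O)ccc(Oc2c(OC(=O)C(C)(C)C)cc(C)cc2COC(=O)C(C)(C)C)c1C(=O)OC | intermediate
16 | methoxytrimethylsilane | CO[Si](C)(C)C | starting material
17 | methallyltrimethylsilane | CC(=C)C[Si](C)(C)C | starting material
18 | O-methyl oxocarbenium ion of 15 (ion pair with the chiral anion) | COc1c(C=[O+]C)ccc(Oc2c(OC(=O)C(C)(C)C)cc(C)cc2COC(=O)C(C)(C)C)c1C(=O)OC | intermediate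
19 | methyl 2-methoxy-3-[(1R)-1-methoxy-3-methylbut-3-en-1-yl]-6-{4-methyl-2-(pivaloyloxy)-6-[(pivaloyloxy)methyl]phenoxy}benzoate | COc1c([C@@H](CC(C)=C)OC)ccc(Oc2c(OC(=O)C(C)(C)C)cc(C)cc2COC(=O)C(C)(C)C)c1C(=O)OC | intermediate
20 | methyl 2-methoxy-3-[(1R)-1-methoxy-3-methylbutyl]-6-{4-methyl-2-(pivaloyloxy)-6-[(pivaloyloxy)methyl]phenoxy}benzoate | COc1c([C@@H](CC(C)C)OC)ccc(Oc2c(OC(=O)C(C)(C)C)cc(C)cc2COC(=O)C(C)(C)C)c1C(=O)OC | intermediate
21 | 6-[2-hydroxy-6-(hydroxymethyl)-4-methylphenoxy]-2-methoxy-3-[(1R)-1-methoxy-3-methylbutyl]benzoic acid | COc1c([C@@H](CC(C)C)OC)ccc(Oc2c(O)cc(C)cc2CO)c1C(=O)O | intermediate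
22 | 6-(2-formyl-6-hydroxy-4-methylphenoxy)-2-methoxy-3-[(1R)-1-methoxy-3-methylbutyl]benzoic acid | COc1c([C@@H](CC(C)C)OC)ccc(Oc2c(O)cc(C)cc2C=O)c1C(=O)O | target

**Step count and risks**

Total step count: 12. Longest linear sequence: 10 steps (steps 3 to 12, from 3-hydroxy-5-methylbenzoic acid); the ring A branch (steps 1 and 2) joins at step 6.

The three steps most likely to fail:

Step 9. The silylated aldehyde may be allylated directly before ether transfer, the ion pair may discriminate the two faces of the oxocarbenium ion poorly, or the product ether may ionise again and lose its configuration or take up a second allyl group. The fallback uses known chemistry and sets out from 15. Asymmetric methallylboration with (+)-B-methallyldiisopinocampheylborane, made from (+)-B-methoxydiisopinocampheylborane and methallylmagnesium chloride (Et2O, −78 °C, ethanolamine work-up), is chemoselective for the aldehyde. By the established facial preference of this reagent family it should add to the Re face to give methyl 3-[(1R)-1-hydroxy-3-methylbut-3-en-1-yl]-2-methoxy-6-{4-methyl-2-(pivaloyloxy)-6-[(pivaloyloxy)methyl]phenoxy}benzoate F1. O-Methylation under non-basic conditions (MeOTf, 2,6-di-tert-butyl-4-methylpyridine, CH2Cl2, 0 °C), which spares the pivalates, then brings the route back at 19.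

Step 5. Lithiation may occur at the ring position next to the methyl group, or at the benzylic CH2 of the MOM ether followed by Wittig rearrangement. The fallback sets out from 7 and replaces the benzylic MOM ether by a lithium alkoxide as co-director. MOMCl with K2CO3 in acetone alkylates only the phenol and gives [3-(methoxymethoxy)-5-methylphenyl]methanol F2. Two equivalents of n-BuLi form the alkoxide, which cannot rearrange, and then metalate between the two oxygen groups; B(OMe)3 and H2O2/NaOH give 2-(hydroxymethyl)-6-(methoxymethoxy)-4-methylphenol F3. TBSCl (1.05 equiv) and imidazole at 0 °C should silylate the primary alcohol in preference to the hindered, hydrogen-bonded phenol and give 2-({[tert-butyl(dimethyl)silyl]oxy}methyl)-6-(methoxymethoxy)-4-methylphenol F4; any aryl silyl ether formed alongside would be cleaved again by K2CO3 in MeOH. SNAr with 5 under the conditions of step 6 gives methyl 6-[2-({[tert-butyl(dimethyl)silyl]oxy}methyl)-6-(methoxymethoxy)-4-methylphenoxy]-3-formyl-2-methoxybenzoate F5. 3 M aq. HCl in THF removes the silyl ether and the MOM group, and the route is rejoined at 13.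

Step 12. The free carboxylic acid may bind to the MnO2 surface so that conversion stalls or material is lost, and the phenol may be over-oxidised on long exposure. The fallback sets out from 20 and changes the order of the end game so that the oxidation is run on an ester. NaOMe in MeOH removes both pivalates by transesterification and cannot change the methyl ester, giving methyl 6-[2-hydroxy-6-(hydroxymethyl)-4-methylphenoxy]-2-methoxy-3-[(1R)-1-methoxy-3-methylbutyl]benzoate F6. MnO2 in CH2Cl2 gives methyl 6-(2-formyl-6-hydroxy-4-methylphenoxy)-2-methoxy-3-[(1R)-1-methoxy-3-methylbutyl]benzoate F7. LiI in pyridine at 100 °C cleaves the hindered methyl ester by SN2 attack at the methyl group, which avoids hot hydroxide in the presence of the aldehyde, and after mild acidification the route arrives at 22.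

**Further compounds**

F1 | step 9 | methyl 3-[(1R)-1-hydroxy-3-methylbut-3-en-1-yl]-2-methoxy-6-{4-methyl-2-(pivaloyloxy)-6-[(pivaloyloxy)methyl]phenoxy}benzoate | COc1c([C@@H](CC(C)=C)O)ccc(Oc2c(OC(=O)C(C)(C)C)cc(C)cc2COC(=O)C(C)(C)C)c1C(=O)OC
F2 | step 5 | [3-(methoxymethoxy)-5-methylphenyl]methanol | Cc1cc(OCOC)cc(CO)c1
F3 | step 5 | 2-(hydroxymethyl)-6-(methoxymethoxy)-4-methylphenol | Cc1cc(OCOC)c(O)c(CO)c1
F4 | step 5 | 2-({[tert-butyl(dimethyl)silyl]oxy}methyl)-6-(methoxymethoxy)-4-methylphenol | Cc1cc(OCOC)c(O)c(CO[Si](C)(C)C(C)(C)C)c1
F5 | step 5 | methyl 6-[2-({[tert-butyl(dimethyl)silyl]oxy}methyl)-6-(methoxymethoxy)-4-methylphenoxy]-3-formyl-2-methoxybenzoate | COc1c(C=O)ccc(Oc2c(OCOC)cc(C)cc2CO[Si](C)(C)C(C)(C)C)c1C(=O)OC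
F6 | step 12 | methyl 6-[2-hydroxy-6-(hydroxymethyl)-4-methylphenoxy]-2-methoxy-3-[(1R)-1-methoxy-3-methylbutyl]benzoate | COc1c([C@@H](CC(C)C)OC)ccc(Oc2c(O)cc(C)cc2CO)c1C(=O)OC
F7 | step 12 | methyl 6-(2-formyl-6-hydroxy-4-methylphenoxy)-2-methoxy-3-[(1R)-1-methoxy-3-methylbutyl]benzoate | COc1c([C@@H](CC(C)C)OC)ccc(Oc2c(O)cc(C)cc2C=O)c1C(=O)OC
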